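A small charge of starting complex, 0.10 M in 4 portions, went into 0.110 M of incoming ligand; this flask is Saturday's run, and I hand it over after 8.00 min.

| setting | Saturday's | flask |
|---|---|---|
| starting complex | 0.10 M (in portions, 4) | 0.10 M (in portions, 4) |
| incoming ligand | 0.11 M | 0.110 M |
| remark | the very flask that is asked about, followed so far; portions every 1.0 min | the portions of starting complex follow each other after 1.0 min, the first at the start |
| time |  | 15 min |

- Saturday's (time / min: starting complex / %, complex with one exchanged / %): 1.00: 23.7, 0.8; 2.00: 47.5, 2.4; 3.00: 69.6, 4.1; 4.00: 91.3, 5.9; 5.00: 88.6, 7.0; 6.00: 85.7, 8.6; 8.00: 80.1, 10.0

(standard deviation of a reading: 0.3 percentage points)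

- what may be going on: complex with two exchanged + incoming ligand <-> leaving ligand + complex with three exchanged; complex with one exchanged + incoming ligand -> leaving ligand + complex with two exchanged; starting complex + incoming ligand -> leaving ligand + complex with one exchanged
- the reaction counts as stopped when no species that holds the starting complex changes by six tenths of a point or more over the second half of the time

1. why nothing more happens at 15 min, or that something still does (it is still moving / forward and back rates have come level / all of the starting complex has reacted / the incoming ligand has run out first)
2. share of the starting complex used up at 15 min
3. complex with one exchanged at 15 min, in percent of the starting complex charged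

Now c(starting complex) reads 80.1% and c(complex with one exchanged) 10.0%. From 4.00 min, with every portion in, to 8.00 min, the starting complex lost 11 percentage points, and 7.1 points of that passed through complex with one exchanged and on. I count turnovers by dividing each flow by the mean amount it left: complex with one exchanged turned over 0.893 times, the starting complex 0.131 times. Their quotient, the turnover ratio, 6.83, is a reading with the scatter in it, and it serves as the selectivity factor between the two steps. Both steps draw on the same incoming ligand at the same moment, so its concentration drops out of the ratio.

Please add no incoming ligand: both steps consume it, and the questions are about this flask as charged with 0.110 M. At this pace complex with one exchanged turns over 1.56 more times by 15 min, more than once, so I expect it near its level, c(complex with one exchanged) = c(starting complex) divided by the turnover ratio.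

The forecast says it is still moving, with 32.5% used up (30.5% to 35%) and 10.3% of complex with one exchanged (9.4% to 11.2%): “the reaction has not stopped and ligand remains”. One division on its conversion gives me 9.88%, lower than its figure.

The flask gives it is still moving, with 31.8% used up and 10.7% of complex with one exchanged.

    complex with two exchanged + incoming ligand ⇌ leaving ligand + complex with three exchanged (K = 0.840, k = 0.0130 M⁻¹ min⁻¹)
    complex with one exchanged + incoming ligand → leaving ligand + complex with two exchanged (k = 2.30 M⁻¹ min⁻¹)
    starting complex + incoming ligand → leaving ligand + complex with one exchanged (k = 0.350 M⁻¹ min⁻¹)

At 15.0 min, complex with one exchanged is made at 0.966 of the rate at which it is used up. Starting complex over complex with one exchanged then stands at 6.35, against the turnover ratio of 6.83. The neighbour flask with 0.040 M of starting complex keeps 63.3% of it; dividing by the turnover ratio gives 9.27% of complex with one exchanged, and that flask holds 10.4%.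

The numbers in the tables were computed from invented constants; the scatter is artificial.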